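The route rests on opening ring C (the dihydrofuran) at C3–CH2OH and O1–C2. This exploits three features: C3 carries a one-carbon branch, O1 sits on C7a of ring B ortho to C3a, and C2 is benzylic to the electron-rich guaiacyl ring A. What remains is an E-stilbene and formaldehyde. One chiral-acid-catalysed Prins addition with oxygen capture should form both bonds, close ring C, set C2 and C3 (trans, 2R,3S) and pass the silyl group from O1 to the new primary oxygen. The precursor is a push–pull E-stilbene: ring B bears an ortho silyl ether, a methoxy group and a methyl ester para to that oxygen; ring A bears a para silyl ether.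

Key step: step 5

Labels: ring A = guaiacyl ring; ring B = benzene ring fused to the furan; ring C = dihydrofuran ring (O1, C2, C3, C3a, C7a); ring D = resorcinol ring. Cα and Cβ are the stilbene carbons on ring B and on ring A; they become C3 and C2. The target is the trans (2R,3S) isomer.

Remarks on the design:
- In precursor 6 the ester is para to the ring-B oxygen and meta to Cα. It polarises the stilbene by draining that oxygen and by induction, not by conjugation with Cα.
- Only a catalytic amount of acid is present, so the silyl group that leaves O1 has one stoichiometric acceptor, the new primary oxygen. The key step is therefore planned as a silyl relay that gives the primary tert-butyldimethylsilyl ether 8 directly, and no separate protection step is needed.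
- The ring-B phenol is silylated after the Heck coupling, so that the labile aryl silyl ether para to the ester is made fresh.
- Ring A keeps its triisopropylsilyl ether to the last step, because a free para phenol would let base open the C2–O1 bond through a quinone methide.

The sense of induction in step 5 would be fixed in a first screen, and whichever antipode of the acid gives the 3S configuration would be used.

**Step 1**
Reactants: 1 methyl vanillate (methyl 4-hydroxy-3-methoxybenzoate)
Product: 2 methyl 4-hydroxy-3-iodo-5-methoxybenzoate (methyl 5-iodovanillate)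
Conditions: NIS (1.05 equiv), TsOH·H2O (10 mol%), MeCN, rt
Reagents that add atoms: N-iodosuccinimide, O=C1CCC(=O)N1I
Why: Electrophilic aromatic iodination, in which the free phenol is the strongest activator and its para position is blocked by the ester, so that iodine should enter the only open ortho position.

**Step 2**
Reactants: 3 2-methoxy-4-vinylphenol (4-vinylguaiacol, commercial)
Product: 4 triisopropyl(2-methoxy-4-vinylphenoxy)silane [3-methoxy-4-(triisopropylsilyloxy)styrene]
Conditions: TIPSCl (1.1 equiv), imidazole (2.2 equiv), CH2Cl2, 0 °C → rt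
Reagents that add atoms: triisopropylsilyl chloride, CC(C)[Si](Cl)(C(C)C)C(C)C
Why: Imidazole-promoted O-silylation of a phenol, which should be clean because the phenol is the only nucleophile present.

**Step 3**
Reactants: 2 methyl 4-hydroxy-3-iodo-5-methoxybenzoate, 4 3-methoxy-4-(triisopropylsilyloxy)styrene
Product: 5 methyl (E)-4-hydroxy-3-methoxy-5-[3-methoxy-4-(triisopropylsilyloxy)styryl]benzoate
Conditions: Pd(OAc)2 (5 mol%), P(o-tol)3 (10 mol%), Et3N (3 equiv), DMF, 90 °C
Reagents that add atoms: none
Why: Mizoroki–Heck reaction, in which oxidative addition of the aryl iodide to zerovalent palladium formed in the flask, insertion of the terminal alkene with the aryl group on its unsubstituted carbon and syn β-hydride elimination should give the E-stilbene, the free ortho phenol and the silyl ether being tolerated under amine base.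

**Step 4**
Reactants: 5 methyl (E)-4-hydroxy-3-methoxy-5-[3-methoxy-4-(triisopropylsilyloxy)styryl]benzoate
Product: 6 methyl (E)-4-(tert-butyldimethylsilyloxy)-3-methoxy-5-[3-methoxy-4-(triisopropylsilyloxy)styryl]benzoate
Conditions: TBSCl (1.5 equiv), imidazole (3 equiv), DMF, rt → 40 °C
Reagents that add atoms: tert-butyldimethylsilyl chloride, CC(C)(C)[Si](C)(C)Cl
Why: Imidazole-promoted O-silylation of the acidic phenol para to the ester, with gentle warming to overcome its two ortho neighbours.

**Step 5**
Reactants: 6 methyl (E)-4-(tert-butyldimethylsilyloxy)-3-methoxy-5-[3-methoxy-4-(triisopropylsilyloxy)styryl]benzoate, 7 formaldehyde (as dried paraformaldehyde)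
Product: 8 methyl (2R,3S)-trans-3-{[(tert-butyldimethylsilyl)oxy]methyl}-7-methoxy-2-[3-methoxy-4-(triisopropylsilyloxy)phenyl]-2,3-dihydrobenzofuran-5-carboxylate
Conditions: IDPi acid (BINOL-derived imidodiphosphorimidate with N-triflyl groups, 5 mol%, the enantiomer that gives 3S), paraformaldehyde (2 equiv of CH2O), cyclohexane–CHCl3 (0.02 M), −20 °C → rt, argon
Reagents that add atoms: none
Why: Proposed new method: the confined chiral acid cracks paraformaldehyde and holds an O-activated formaldehyde in its pocket (protonated in the first turnover, O-silylated by the silylated counter-anion thereafter); Cα of stilbene 6 adds to it and the charge settles on Cβ as a quinone-methide-like cation delocalised into the 4-silyloxy ring A, the closest known reaction type being the imidodiphosphorimidate-catalysed asymmetric Prins reaction of styrenes with paraformaldehyde, which normally ends in 1,3-dioxanes, combined with silylium counter-anion catalysis for the silyl transfer. Ring C closes when the silyl ether oxygen of ring B adds to C2 of this cation, a 5-exo-trig closure with respect to the C2=C1' bond of the cation (formally 5-endo with respect to the stilbene alkene), and the silyloxonium ion so formed hands its tert-butyldimethylsilyl group to the new primary oxygen, directly or through the counter-anion, which restores the active catalyst and leaves no co-product. C3 is set in the C–C bond-forming event by the chiral counter-anion, which shields one face of Cα, and C2 is set by the substrate, because O1 adds to the planar cation anti to the C3 substituent and a cis isomer could revert through acid-mediated reopening of the C2–O1 bond to the more stable trans isomer. The step needs regioselectivity for C–C bond formation at Cα, which the substrate secures: a Cβ cation is stabilised by the para silyloxy group of ring A, whereas a Cα cation would lie meta to the ester and the methoxy group of ring B and be served only by an ortho oxygen that is twisted by its two neighbours and drained by the para ester. It also needs O1 to outrun a second formaldehyde, proton loss from C3 and attack by another stilbene, which the five-membered tether, a small excess of formaldehyde, high dilution and low temperature are meant to secure.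

**Step 6**
Reactants: 8 methyl (2R,3S)-trans-3-{[(tert-butyldimethylsilyl)oxy]methyl}-7-methoxy-2-[3-methoxy-4-(triisopropylsilyloxy)phenyl]-2,3-dihydrobenzofuran-5-carboxylate
Product: 9 [(2R,3S)-3-{[(tert-butyldimethylsilyl)oxy]methyl}-7-methoxy-2-[3-methoxy-4-(triisopropylsilyloxy)phenyl]-2,3-dihydrobenzofuran-5-yl]methanol
Conditions: i-Bu2AlH (2.5 equiv), CH2Cl2, −78 → 0 °C; aq. potassium sodium tartrate
Reagents that add atoms: none
Why: Hydride reduction of the aryl ester to the benzylic alcohol with diisobutylaluminium hydride, under which both silyl ethers and the ether bonds of ring C should be inert at low temperature, so that C2 and C3 are untouched.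

**Step 7**
Reactants: 9 [(2R,3S)-3-{[(tert-butyldimethylsilyl)oxy]methyl}-7-methoxy-2-[3-methoxy-4-(triisopropylsilyloxy)phenyl]-2,3-dihydrobenzofuran-5-yl]methanol
Product: 10 (2R,3S)-3-{[(tert-butyldimethylsilyl)oxy]methyl}-7-methoxy-2-[3-methoxy-4-(triisopropylsilyloxy)phenyl]-2,3-dihydrobenzofuran-5-carbaldehyde
Conditions: activated MnO2 (15 equiv), CH2Cl2, rt
Reagents that add atoms: none
Why: Chemoselective MnO2 oxidation of a benzylic alcohol, which should stop at the aldehyde and leave the silyl ethers and both stereocentres alone.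

**Step 8**
Reactants: 11 3,5-dihydroxybenzaldehyde
Product: 12 3,5-bis(tert-butyldimethylsilyloxy)benzaldehyde
Conditions: TBSCl (2.4 equiv), imidazole (5 equiv), DMF, rt
Reagents that add atoms: tert-butyldimethylsilyl chloride, CC(C)(C)[Si](C)(C)Cl
Why: Imidazole-promoted O-silylation of both phenols, the aldehyde being inert to the reagents.

**Step 9**
Reactants: 12 3,5-bis(tert-butyldimethylsilyloxy)benzaldehyde
Product: 13 [3,5-bis(tert-butyldimethylsilyloxy)phenyl]methanol
Conditions: NaBH4 (1 equiv), THF–EtOH, 0 °C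
Reagents that add atoms: none
Why: Borohydride reduction of an aryl aldehyde, fast enough at 0 °C that the aryl silyl ethers should survive the brief contact with alkoxide.

**Step 10**
Reactants: 13 [3,5-bis(tert-butyldimethylsilyloxy)phenyl]methanol
Product: 14 3,5-bis(tert-butyldimethylsilyloxy)benzyl bromide
Conditions: CBr4 (1.3 equiv), PPh3 (1.3 equiv), CH2Cl2, 0 °C
Reagents that add atoms: carbon tetrabromide, BrC(Br)(Br)Br
Why: Appel bromination, which turns the benzylic alcohol into the bromide through its alkoxyphosphonium salt under neutral conditions that spare the aryl silyl ethers.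

**Step 11**
Reactants: 14 3,5-bis(tert-butyldimethylsilyloxy)benzyl bromide
Product: 15 diethyl [3,5-bis(tert-butyldimethylsilyloxy)benzyl]phosphonate
Conditions: P(OEt)3 (3 equiv, neat), 130 °C
Reagents that add atoms: triethyl phosphite, CCOP(OCC)OCC
Why: Michaelis–Arbuzov reaction, in which the benzylic bromide alkylates phosphorus and bromide then dealkylates the phosphonium ion, the volatile bromoethane leaving the melt.

**Step 12**
Reactants: 10 (2R,3S)-3-{[(tert-butyldimethylsilyl)oxy]methyl}-7-methoxy-2-[3-methoxy-4-(triisopropylsilyloxy)phenyl]-2,3-dihydrobenzofuran-5-carbaldehyde, 15 diethyl [3,5-bis(tert-butyldimethylsilyloxy)benzyl]phosphonate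
Product: 17 (2R,3S)-5-[(E)-3,5-bis(tert-butyldimethylsilyloxy)styryl]-3-{[(tert-butyldimethylsilyl)oxy]methyl}-7-methoxy-2-[3-methoxy-4-(triisopropylsilyloxy)phenyl]-2,3-dihydrobenzofuran, via potassium phosphonate carbanion 16 (not isolated)
Conditions: 15 (1.3 equiv), KN(SiMe3)2 (1.25 equiv), THF, −78 °C; then 10, −78 °C → rt
Reagents that add atoms: none
Why: Horner–Wadsworth–Emmons olefination with a benzylic phosphonate carbanion, which should give the E-stilbene through reversible addition and syn elimination of diethyl phosphate, while the non-nucleophilic amide base and the intact silyl ether on ring A keep the C2–O1 bond closed.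

**Step 13**
Reactants: 17 (2R,3S)-5-[(E)-3,5-bis(tert-butyldimethylsilyloxy)styryl]-3-{[(tert-butyldimethylsilyl)oxy]methyl}-7-methoxy-2-[3-methoxy-4-(triisopropylsilyloxy)phenyl]-2,3-dihydrobenzofuran
Product: 18 gnetofuran A, 5-{(E)-2-[(2R,3S)-2-(4-hydroxy-3-methoxyphenyl)-3-(hydroxymethyl)-7-methoxy-2,3-dihydrobenzofuran-5-yl]vinyl}benzene-1,3-diol
Conditions: Bu4NF (6 equiv), AcOH (6 equiv), THF, 0 °C → rt, argon
Reagents that add atoms: none
Why: Fluoride-mediated silyl ether cleavage of all four Si–O bonds, driven by the strong Si–F bond and buffered with acetic acid so that no phenoxide builds up that could open ring C through a para-quinone methide or oxidise the stilbene.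

**Compound list**

1 | methyl vanillate (methyl 4-hydroxy-3-methoxybenzoate) | COC(=O)c1ccc(O)c(OC)c1 | starting material
2 | methyl 4-hydroxy-3-iodo-5-methoxybenzoate | COC(=O)c1cc(I)c(O)c(OC)c1 | intermediate
3 | 2-methoxy-4-vinylphenol | C=Cc1ccc(O)c(OC)c1 | starting material
4 | triisopropyl(2-methoxy-4-vinylphenoxy)silane | C=Cc1ccc(O[Si](C(C)C)(C(C)C)C(C)C)c(OC)c1 | intermediate
5 | methyl (E)-4-hydroxy-3-methoxy-5-[3-methoxy-4-(triisopropylsilyloxy)styryl]benzoate | COC(=O)c1cc(OC)c(O)c(/C=C/c2ccc(O[Si](C(C)C)(C(C)C)C(C)C)c(OC)c2)c1 | intermediate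
6 | methyl (E)-4-(tert-butyldimethylsilyloxy)-3-methoxy-5-[3-methoxy-4-(triisopropylsilyloxy)styryl]benzoate | COC(=O)c1cc(OC)c(O[Si](C)(C)C(C)(C)C)c(/C=C/c2ccc(O[Si](C(C)C)(C(C)C)C(C)C)c(OC)c2)c1 | intermediate
7 | formaldehyde (used as paraformaldehyde) | C=O | starting material
8 | methyl (2R,3S)-trans-3-{[(tert-butyldimethylsilyl)oxy]methyl}-7-methoxy-2-[3-methoxy-4-(triisopropylsilyloxy)phenyl]-2,3-dihydrobenzofuran-5-carboxylate | COc1cc([C@@H]2Oc3c(OC)cc(C(=O)OC)cc3[C@H]2CO[Si](C)(C)C(C)(C)C)ccc1O[Si](C(C)C)(C(C)C)C(C)C | intermediate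
9 | [(2R,3S)-3-{[(tert-butyldimethylsilyl)oxy]methyl}-7-methoxy-2-[3-methoxy-4-(triisopropylsilyloxy)phenyl]-2,3-dihydrobenzofuran-5-yl]methanol | COc1cc([C@@H]2Oc3c(OC)cc(CO)cc3[C@H]2CO[Si](C)(C)C(C)(C)C)ccc1O[Si](C(C)C)(C(C)C)C(C)C | intermediate
10 | (2R,3S)-3-{[(tert-butyldimethylsilyl)oxy]methyl}-7-methoxy-2-[3-methoxy-4-(triisopropylsilyloxy)phenyl]-2,3-dihydrobenzofuran-5-carbaldehyde | COc1cc([C@@H]2Oc3c(OC)cc(C=O)cc3[C@H]2CO[Si](C)(C)C(C)(C)C)ccc1O[Si](C(C)C)(C(C)C)C(C)C | intermediate
11 | 3,5-dihydroxybenzaldehyde | O=Cc1cc(O)cc(O)c1 | starting material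
12 | 3,5-bis(tert-butyldimethylsilyloxy)benzaldehyde | O=Cc1cc(O[Si](C)(C)C(C)(C)C)cc(O[Si](C)(C)C(C)(C)C)c1 | intermediate
13 | [3,5-bis(tert-butyldimethylsilyloxy)phenyl]methanol | OCc1cc(O[Si](C)(C)C(C)(C)C)cc(O[Si](C)(C)C(C)(C)C)c1 | intermediate
14 | 3,5-bis(tert-butyldimethylsilyloxy)benzyl bromide | BrCc1cc(O[Si](C)(C)C(C)(C)C)cc(O[Si](C)(C)C(C)(C)C)c1 | intermediate
15 | diethyl [3,5-bis(tert-butyldimethylsilyloxy)benzyl]phosphonate | CCOP(=O)(Cc1cc(O[Si](C)(C)C(C)(C)C)cc(O[Si](C)(C)C(C)(C)C)c1)OCC | intermediate
16 | potassium phosphonate carbanion of 15 (not isolated) | CCOP(=O)([CH-]c1cc(O[Si](C)(C)C(C)(C)C)cc(O[Si](C)(C)C(C)(C)C)c1)OCC.[K+] | intermediate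
17 | (2R,3S)-5-[(E)-3,5-bis(tert-butyldimethylsilyloxy)styryl]-3-{[(tert-butyldimethylsilyl)oxy]methyl}-7-methoxy-2-[3-methoxy-4-(triisopropylsilyloxy)phenyl]-2,3-dihydrobenzofuran | COc1cc([C@@H]2Oc3c(OC)cc(/C=C/c4cc(O[Si](C)(C)C(C)(C)C)cc(O[Si](C)(C)C(C)(C)C)c4)cc3[C@H]2CO[Si](C)(C)C(C)(C)C)ccc1O[Si](C(C)C)(C(C)C)C(C)C | intermediate
18 | gnetofuran A | COc1cc([C@@H]2Oc3c(OC)cc(/C=C/c4cc(O)cc(O)c4)cc3[C@H]2CO)ccc1O | target

Total step count: 13. Longest linear sequence: 8 steps (steps 1, 3, 4, 5, 6, 7, 12 and 13).

**Steps most likely to fail**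

Step 5 (new method). The benzylic cation may be intercepted by a second formaldehyde before O1 closes, the electron-rich stilbene may be protonated and oligomerise, the acid pocket may discriminate the faces of a 1,2-disubstituted alkene poorly, or water carried in with paraformaldehyde may divert the silyl relay. The fallback uses known chemistry, sets out from 2 and comes back to the route at 10: ring C would be closed by C2–C3 bond formation through an enantioselective dirhodium-carbenoid C–H insertion. Vanillin would be silylated (TIPSCl, imidazole) to 3-methoxy-4-(triisopropylsilyloxy)benzaldehyde F1 and reduced with NaBH4 to [3-methoxy-4-(triisopropylsilyloxy)phenyl]methanol F2. Mitsunobu etherification of 2 with F2 (PPh3, diisopropyl azodicarboxylate) would give methyl 3-iodo-5-methoxy-4-{[3-methoxy-4-(triisopropylsilyloxy)benzyl]oxy}benzoate F3. Palladium-catalysed α-arylation of the Reformatsky reagent BrZnCH2CO2Me (Pd(dba)2, P(t-Bu)3, THF) would give methyl 3-methoxy-5-(2-methoxy-2-oxoethyl)-4-{[3-methoxy-4-(triisopropylsilyloxy)benzyl]oxy}benzoate F4, and Regitz diazo transfer (p-acetamidobenzenesulfonyl azide, DBU) would give methyl 3-(1-diazo-2-methoxy-2-oxoethyl)-5-methoxy-4-{[3-methoxy-4-(triisopropylsilyloxy)benzyl]oxy}benzoate F5. Insertion of the carbenoid formed with Rh2(S-PTTL)4, dirhodium tetrakis[N-phthaloyl-(S)-tert-leucinate], or its antipode into the benzylic ether C–H bond would close ring C and set C2, giving dimethyl (2R,3S)-cis-7-methoxy-2-[3-methoxy-4-(triisopropylsilyloxy)phenyl]-2,3-dihydrobenzofuran-3,5-dicarboxylate F6. DBU would epimerise C3 to dimethyl (2R,3R)-trans-7-methoxy-2-[3-methoxy-4-(triisopropylsilyloxy)phenyl]-2,3-dihydrobenzofuran-3,5-dicarboxylate F7. i-Bu2AlH would reduce both esters to [(2R,3S)-trans-7-methoxy-2-[3-methoxy-4-(triisopropylsilyloxy)phenyl]-2,3-dihydrobenzofuran-3,5-diyl]dimethanol F8, and MnO2 would oxidise only the benzylic alcohol to (2R,3S)-3-(hydroxymethyl)-7-methoxy-2-[3-methoxy-4-(triisopropylsilyloxy)phenyl]-2,3-dihydrobenzofuran-5-carbaldehyde F9. TBSCl with imidazole would then give 10.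

Step 12. Addition of the phosphonate carbanion to the electron-rich aldehyde may be incomplete, and the strong base may strip aryl silyl groups. The fallback sets out from 10 and comes back at 17: the alkene would be made by a Heck coupling instead of a carbonyl olefination with the resorcinol fragment. Wittig methylenation of 10 with the far more reactive Ph3P=CH2 (THF, 0 °C) would give tert-butyl{[(2R,3S)-7-methoxy-2-[3-methoxy-4-(triisopropylsilyloxy)phenyl]-5-vinyl-2,3-dihydrobenzofuran-3-yl]methoxy}dimethylsilane F10. Commercial 5-bromoresorcinol would be silylated (TBSCl, imidazole) to 1-bromo-3,5-bis(tert-butyldimethylsilyloxy)benzene F11. Mizoroki–Heck coupling of F10 with F11 (Pd2(dba)3, P(t-Bu)3, Cy2NMe, dioxane, 60 °C) would give 17.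

Step 3. Arylation may occur in part at the internal alkene carbon, the electron-rich styrene may polymerise at 90 °C, and the phenoxide may slow the catalyst. The fallback sets out from 4 and 2 and comes back at 5: the alkene geometry would be fixed before the C–C coupling. Cross-metathesis of 4 with vinylboronic acid pinacol ester (second-generation Grubbs catalyst, RuCl2(H2IMes)(PCy3)(=CHPh), CH2Cl2, 40 °C) would give (E)-2-[3-methoxy-4-(triisopropylsilyloxy)styryl]-4,4,5,5-tetramethyl-1,3,2-dioxaborolane F12. Suzuki–Miyaura coupling of F12 with 2 (PdCl2(dppf), K3PO4, dioxane–H2O, 70 °C) would give 5.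

**Further compounds**

F1 | step 5 | 3-methoxy-4-(triisopropylsilyloxy)benzaldehyde | COc1cc(C=O)ccc1O[Si](C(C)C)(C(C)C)C(C)C
F2 | step 5 | [3-methoxy-4-(triisopropylsilyloxy)phenyl]methanol | COc1cc(CO)ccc1O[Si](C(C)C)(C(C)C)C(C)C
F3 | step 5 | methyl 3-iodo-5-methoxy-4-{[3-methoxy-4-(triisopropylsilyloxy)benzyl]oxy}benzoate | COC(=O)c1cc(I)c(OCc2ccc(O[Si](C(C)C)(C(C)C)C(C)C)c(OC)c2)c(OC)c1
F4 | step 5 | methyl 3-methoxy-5-(2-methoxy-2-oxoethyl)-4-{[3-methoxy-4-(triisopropylsilyloxy)benzyl]oxy}benzoate | COC(=O)Cc1cc(C(=O)OC)cc(OC)c1OCc1ccc(O[Si](C(C)C)(C(C)C)C(C)C)c(OC)c1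
F5 | step 5 | methyl 3-(1-diazo-2-methoxy-2-oxoethyl)-5-methoxy-4-{[3-methoxy-4-(triisopropylsilyloxy)benzyl]oxy}benzoate | COC(=O)C(=[N+]=[N-])c1cc(C(=O)OC)cc(OC)c1OCc1ccc(O[Si](C(C)C)(C(C)C)C(C)C)c(OC)c1
F6 | step 5 | dimethyl (2R,3S)-cis-7-methoxy-2-[3-methoxy-4-(triisopropylsilyloxy)phenyl]-2,3-dihydrobenzofuran-3,5-dicarboxylate | COc1cc([C@@H]2Oc3c(OC)cc(C(=O)OC)cc3[C@@H]2C(=O)OC)ccc1O[Si](C(C)C)(C(C)C)C(C)C
F7 | step 5 | dimethyl (2R,3R)-trans-7-methoxy-2-[3-methoxy-4-(triisopropylsilyloxy)phenyl]-2,3-dihydrobenzofuran-3,5-dicarboxylate | COc1cc([C@@H]2Oc3c(OC)cc(C(=O)OC)cc3[C@H]2C(=O)OC)ccc1O[Si](C(C)C)(C(C)C)C(C)C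
F8 | step 5 | [(2R,3S)-trans-7-methoxy-2-[3-methoxy-4-(triisopropylsilyloxy)phenyl]-2,3-dihydrobenzofuran-3,5-diyl]dimethanol | COc1cc([C@@H]2Oc3c(OC)cc(CO)cc3[C@H]2CO)ccc1O[Si](C(C)C)(C(C)C)C(C)C
F9 | step 5 | (2R,3S)-3-(hydroxymethyl)-7-methoxy-2-[3-methoxy-4-(triisopropylsilyloxy)phenyl]-2,3-dihydrobenzofuran-5-carbaldehyde | COc1cc([C@@H]2Oc3c(OC)cc(C=O)cc3[C@H]2CO)ccc1O[Si](C(C)C)(C(C)C)C(C)C
F10 | step 12 | tert-butyl{[(2R,3S)-7-methoxy-2-[3-methoxy-4-(triisopropylsilyloxy)phenyl]-5-vinyl-2,3-dihydrobenzofuran-3-yl]methoxy}dimethylsilane | COc1cc([C@@H]2Oc3c(OC)cc(C=C)cc3[C@H]2CO[Si](C)(C)C(C)(C)C)ccc1O[Si](C(C)C)(C(C)C)C(C)C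
F11 | step 12 | 1-bromo-3,5-bis(tert-butyldimethylsilyloxy)benzene | Brc1cc(O[Si](C)(C)C(C)(C)C)cc(O[Si](C)(C)C(C)(C)C)c1
F12 | step 3 | (E)-2-[3-methoxy-4-(triisopropylsilyloxy)styryl]-4,4,5,5-tetramethyl-1,3,2-dioxaborolane | COc1cc(/C=C/B2OC(C)(C)C(C)(C)O2)ccc1O[Si](C(C)C)(C(C)C)C(C)C
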